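The runs were generated by integration for an exercise, and the scatter is random.

Ask what share of the Sub charged to the north-east run stands as Prd at the asked time.

| flask | Sub | Rgt | Cat | time |
|---|---|---|---|---|
| south | 0.250 M | 0.275 M | 0.0250 M |  |
| west | 0.750 M | 0.275 M | 0.0250 M |  |
| north | 0.250 M | 0.410 M | 0.0250 M |  |
| north-west | 0.250 M | 0.275 M | 0.0750 M |  |
| north-east | 0.0830 M | 0.830 M | 0.0250 M | 22 min |

| south run: time / min | south run: [Prd] / M | west run: time / min | west run: [Prd] / M | north run: time / min | north run: [Prd] / M | north-west run: time / min | north-west run: [Prd] / M |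
|---|---|---|---|---|---|---|---|
| 0.88 | 0.0198 | 0.88 | 0.0555 | 0.88 | 0.0308 | 0.88 | 0.0563 |
| 1.4 | 0.0309 | 1.4 | 0.0799 | 1.4 | 0.0446 | 1.4 | 0.0744 |
| 2.2 | 0.0454 | 2.2 | 0.1085 | 2.2 | 0.0624 | 2.2 | 0.1004 |
| 3.5 | 0.0635 | 3.5 | 0.1436 | 3.5 | 0.0895 | 3.5 | 0.1269 |
| 5.5 | 0.0828 | 5.5 | 0.1736 | 5.5 | 0.1169 | 5.5 | 0.1526 |
| 8.8 | 0.1077 | 8.8 | 0.2011 | 8.8 | 0.1443 | 8.8 | 0.1749 |
| 14 | 0.1283 | 14 | 0.2195 | 14 | 0.1643 | 14 | 0.1853 |
| 22 | 0.1435 | 22 | 0.2228 | 22 | 0.1753 | 22 | 0.1889 |

(scatter of a reading: 0.001 M)

1. reaction order in [Sub] at the outset, round the charge of the south run, defined at two percent of the Sub turned into Prd (one fixed amount of Prd, the same in the runs compared)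
2. reaction order in [Cat] at the outset, round the charge of the south run, defined at two percent of the Sub turned into Prd
3. Prd in the north-east run at 22 min, as a share of the Sub charged

- Overall: Sub + Rgt -> Prd, with Cat as catalyst.
- Constant volume, constant temperature.
- An order is taken over about fifteen percent of the charge, up and down.

Start with the south run. Put its reading at 2.2 min into the integrated law for rate = k[Sub][Rgt]. The north-east run has the same [Cat], and its [Rgt] stands at 10.0 times its [Sub], so Sub is the limiting reagent. Freeze [Rgt] there and treat the flask as pseudo-first-order, with k′ = k[Rgt] = 0.301 min⁻¹.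

Take first order in [Sub] and in [Cat]. With 3.00 times the charge of each, the first west and north-west readings stand at 2.80 and 2.84 times the south one.

Subtract 1/k′ from the asked time: 18.7 min estimates the mean age of Prd, the time it has on average stood in the north-east flask.

Now size a possible leak of Prd. In the west run Rgt is limiting, and at 22 min Prd stands 0.0522 M short of the Rgt charged. Take the mean age in the west run as roughly 18.5 min, counted from 3.5 min, where Prd has reached 64.5% of its last reading. Count the whole gap as leaked Prd. That gives a rough upper estimate of 0.0127 min⁻¹ for a first-order leak, since some of that Rgt may stand unreacted. Over the north-east age this rate leaves 78.9%, so commit to a share between that low estimate and 99.9%, the frozen reckoning without a leak.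

The forecast gives orders in [Sub] and [Cat] of 1 (0.85 to 1.15) and 1 (0.85 to 1.15), and a north-east share of 97.5% (93% to 99.5%), holding that “the catalyst appears to die”.

The simulation gives orders in [Sub] and [Cat] of 1.0 and 1.0, with west and north-west rates over the south rate of 3.0 and 3.0, and a north-east share of 85.6%.

    Cat + Sub + Rgt → Prd + Cat (15.12 M⁻² min⁻¹)
    Prd → Q (0.007200 min⁻¹)
    2 Sub → E (0.07320 M⁻¹ min⁻¹)

The reason is the path from Prd to Q: take it from the north-east run and Prd at the asked time goes from 85.6% to 97.9%. That is 12 percentage points, or 85% of what is missing. Set k2 on the carried age and the fraction of Prd surviving in the north-east run comes to 87.4%.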